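**Strategy.** The route rests on disconnecting the ring-fusion bond C3a–C7a of the hydrindane. It is formed by a bromonium-initiated cation–olefin closure that copies the presumed marine biogenesis of β-bromo quaternary carbons: an enantiopure bromonium ion, released from an open-chain β-bromo tertiary alcohol, is captured by the enol carbon of a β-keto ester. One operation closes ring B, builds quaternary C3a beside the equatorial C4 bromide and fixes C7a; it exploits the C4–Br/C3a(CH3) pair of ring B. The precursor is an acyclic bromohydrin keto ester from a Sharpless epoxide and acetoacetate dianion. Ring A follows by nitrile oxide cycloaddition; ring C is a bromocyclohexanone made the same way.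

Key step: step 6

Remarks on the chemistry:
- Locants: hydrindane (octahydro-1H-indene) C1, C2, C3, C3a, C4–C7, C7a. Ring A is the cyclopentane, ring B the cyclohexane of the hydrindane, ring C the 4-bromo-1-hydroxy-3,3-dimethylcyclohexyl ring. C1' is the acetoxy-bearing carbon between C1 and ring C.
- Silyl ether 1 is taken as purchasable (otherwise one silylation of but-3-yn-1-ol).

**Fragment 1 (rings B and A precursor)**

Step 1
Reactants: 1 tert-butyl(but-3-yn-1-yloxy)diphenylsilane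
Product: 2 (2E)-5-[(tert-butyldiphenylsilyl)oxy]-3-methylpent-2-en-1-ol
Conditions: Me3Al, Cp2ZrCl2 (0.25 equiv), CH2Cl2, 0 °C → rt; then n-BuLi, (CH2O)n, THF, −78 °C → rt
Reagents that add atoms: trimethylaluminium C[Al](C)C; paraformaldehyde (as formaldehyde) C=O
Why: Zirconium-catalysed carboalumination (Negishi carboalumination) adds CH3 and Al syn across the alkyne with Al at the terminus, and the alkenylalanate then adds to formaldehyde with retention, so the trisubstituted alkene should be E (CH2CH2OSi trans to CH2OH).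

Step 2
Reactants: 2 (2E)-5-[(tert-butyldiphenylsilyl)oxy]-3-methylpent-2-en-1-ol
Product: 3 [(2R,3R)-3-{2-[(tert-butyldiphenylsilyl)oxy]ethyl}-3-methyloxiran-2-yl]methanol
Conditions: Ti(OiPr)4 (10 mol %), D-(−)-diethyl tartrate (12 mol %), t-BuOOH, 4 Å molecular sieves, CH2Cl2, −20 °C
Reagents that add atoms: tert-butyl hydroperoxide CC(C)(C)OO
Why: Sharpless asymmetric epoxidation of an E-allylic alcohol: the D-(−)-tartrate catalyst should deliver oxygen to the face that gives the (2R,3R)-epoxide (mirror image of the geraniol/L-(+)-tartrate outcome), which fixes the later C4 and C3a centres.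

Step 3
Reactants: 3 [(2R,3R)-3-{2-[(tert-butyldiphenylsilyl)oxy]ethyl}-3-methyloxiran-2-yl]methanol
Product: 4 [(2R,3R)-3-{2-[(tert-butyldiphenylsilyl)oxy]ethyl}-3-methyloxiran-2-yl]methyl 4-methylbenzenesulfonate
Conditions: TsCl, Et3N, DMAP (cat.), CH2Cl2, 0 °C
Reagents that add atoms: 4-methylbenzenesulfonyl chloride Cc1ccc(cc1)S(Cl)(=O)=O
Why: Sulfonylation of the primary alcohol (tosylate formation) leaves the epoxide and the silyl ether untouched; no stereocentre is involved.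

Step 4
Reactants: 4 [(2R,3R)-3-{2-[(tert-butyldiphenylsilyl)oxy]ethyl}-3-methyloxiran-2-yl]methyl 4-methylbenzenesulfonate; 5 methyl 3-oxobutanoate
Product: 6 methyl 5-[(2R,3R)-3-{2-[(tert-butyldiphenylsilyl)oxy]ethyl}-3-methyloxiran-2-yl]-3-oxopentanoate
Conditions: 5, NaH, THF, 0 °C; n-BuLi, 0 °C; then 4, 0 °C → rt
Reagents that add atoms: none
Why: γ-Alkylation of the acetoacetate dianion: the terminal carbanion should displace the primary tosylate by SN2 (activated by the adjacent oxirane) faster than it opens the trisubstituted epoxide, so both stereocentres are carried over.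

Step 5
Reactants: 6 methyl 5-[(2R,3R)-3-{2-[(tert-butyldiphenylsilyl)oxy]ethyl}-3-methyloxiran-2-yl]-3-oxopentanoate
Product: 7 methyl (6S,7R)-6-bromo-9-[(tert-butyldiphenylsilyl)oxy]-7-hydroxy-7-methyl-3-oxononanoate
Conditions: Li2NiBr4, THF, 0 °C → rt; pH 7 buffer
Reagents that add atoms: dilithium tetrabromonickelate [Li+].[Li+].[Ni+2].[Br-].[Br-].[Br-].[Br-]
Why: Epoxide opening by soft bromide from Li2NiBr4 should follow an SN2 course at the less substituted oxirane carbon with inversion, giving the anti bromohydrin with a secondary (6S) bromide and the tertiary (7R) alcohol.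

Step 6
Reactants: 7 methyl (6S,7R)-6-bromo-9-[(tert-butyldiphenylsilyl)oxy]-7-hydroxy-7-methyl-3-oxononanoate
Product: 9 methyl (1S,5S,6S)-5-bromo-6-{2-[(tert-butyldiphenylsilyl)oxy]ethyl}-6-methyl-2-oxocyclohexane-1-carboxylate, via bromonium ion 8 (not isolated)
Conditions: SnCl4 (2.2 equiv), CH2Cl2, −78 → −30 °C; aq. NaHCO3
Reagents that add atoms: none
Why: SnCl4 chelates the β-keto ester as its tin enolate and ionises the tertiary C7–OH with anchimeric help from the anti C6–Br, giving bromonium ion 8 of fixed configuration (Br on the face opposite the former epoxide oxygen); the enol carbon C2 then opens it at the tertiary carbon anti to bromine and forms the future C3a–C7a bond. The closest known reaction types are the SnCl4-mediated cation–olefin cyclisation of epoxy or alkenyl β-keto esters and the bromonium-induced polyene cyclisation, entered here stereospecifically from a bromohydrin. Ring B should close in a 6-(enolendo)-exo-tet mode through a chair in which bromine and the CH2CH2OSi arm are equatorial and the future C3a methyl is axial. The bromide centre keeps the configuration set in step 5, the quaternary centre is set by the anti opening of the bromonium ion (net retention at the carbinol carbon), and the epimerisable ester-bearing centre should settle with the ester equatorial. The step needs C- over O-alkylation, which the tin chelate secures (an O-cyclised enol ether reionises under SnCl4), and capture faster than bromonium transfer, which the intramolecular six-membered closure secures.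

Step 7
Reactants: 9 methyl (1S,5S,6S)-5-bromo-6-{2-[(tert-butyldiphenylsilyl)oxy]ethyl}-6-methyl-2-oxocyclohexane-1-carboxylate
Product: 10 methyl (1S,2R,5S,6S)-5-bromo-6-{2-[(tert-butyldiphenylsilyl)oxy]ethyl}-2-hydroxy-2,6-dimethylcyclohexane-1-carboxylate
Conditions: MeMgBr, CeCl3, THF, −78 °C
Reagents that add atoms: methylmagnesium bromide C[Mg]Br
Why: Cerium-mediated Grignard 1,2-addition should outrun enolisation of the hindered β-keto ester, and the methyl group should enter equatorially, anti to the axial C6 methyl, so that the new tertiary hydroxyl is axial (2R, the later C7).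

Step 8
Reactants: 10 methyl (1S,2R,5S,6S)-5-bromo-6-{2-[(tert-butyldiphenylsilyl)oxy]ethyl}-2-hydroxy-2,6-dimethylcyclohexane-1-carboxylate
Product: 11 methyl (1S,2R,5S,6S)-5-bromo-6-{2-[(tert-butyldiphenylsilyl)oxy]ethyl}-2,6-dimethyl-2-[(triethylsilyl)oxy]cyclohexane-1-carboxylate
Conditions: Et3SiOTf, 2,6-lutidine, CH2Cl2, −78 → 0 °C
Reagents that add atoms: triethylsilyl trifluoromethanesulfonate CC[Si](CC)(CC)OS(=O)(=O)C(F)(F)F
Why: Silyl triflate silylation of the hindered tertiary alcohol, needed to block β-elimination and retro-aldol cleavage of the β-oxy aldehyde in step 9 and O-acetylation in step 15.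

Step 9
Reactants: 11 methyl (1S,2R,5S,6S)-5-bromo-6-{2-[(tert-butyldiphenylsilyl)oxy]ethyl}-2,6-dimethyl-2-[(triethylsilyl)oxy]cyclohexane-1-carboxylate
Product: 13 (1S,2R,5S,6S)-5-bromo-6-{2-[(tert-butyldiphenylsilyl)oxy]ethyl}-1-ethynyl-2,6-dimethyl-2-[(triethylsilyl)oxy]cyclohexane, via aldehyde 12 (not isolated)
Conditions: iBu2AlH, CH2Cl2, −78 °C; then MeOH, dimethyl (1-diazo-2-oxopropyl)phosphonate, K2CO3, −78 °C → rt
Reagents that add atoms: dimethyl (1-diazo-2-oxopropyl)phosphonate COP(=O)(OC)C(=[N+]=[N-])C(C)=O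
Why: Low-temperature iBu2AlH reduction should stop at the aluminium hemiacetal of the hindered ester, which releases aldehyde 12 in methanol for Seyferth–Gilbert homologation with the Ohira–Bestmann reagent; the equatorial C1 centre is the stable epimer and should not change.

**Fragment 2 (ring C)**

Step 10
Reactants: 14 3-methylbut-2-en-1-ol
Product: 16 [(2R)-3,3-dimethyloxiran-2-yl]methyl 4-methylbenzenesulfonate, via epoxy alcohol 15 (not isolated)
Conditions: Ti(OiPr)4 (cat.), D-(−)-diethyl tartrate (cat.), t-BuOOH, 4 Å molecular sieves, CH2Cl2, −20 °C; then Et3N, DMAP (cat.), TsCl, −10 °C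
Reagents that add atoms: tert-butyl hydroperoxide CC(C)(C)OO; 4-methylbenzenesulfonyl chloride Cc1ccc(cc1)S(Cl)(=O)=O
Why: Sharpless asymmetric epoxidation with in situ tosylation of the water-soluble epoxy alcohol; the D-(−)-tartrate catalyst should give the (2R)-epoxide, the source of the ring C bromide centre.

Step 11
Reactants: 16 [(2R)-3,3-dimethyloxiran-2-yl]methyl 4-methylbenzenesulfonate; 17 tert-butyl 3-oxobutanoate
Product: 18 tert-butyl 5-[(2R)-3,3-dimethyloxiran-2-yl]-3-oxopentanoate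
Conditions: 17, NaH, THF, 0 °C; n-BuLi, 0 °C; then 16, 0 °C → rt
Reagents that add atoms: none
Why: γ-Alkylation of the acetoacetate dianion by SN2 displacement of the primary tosylate, as in step 4, with the epoxide stereocentre untouched.

Step 12
Reactants: 18 tert-butyl 5-[(2R)-3,3-dimethyloxiran-2-yl]-3-oxopentanoate
Product: 19 tert-butyl (6S)-6-bromo-7-hydroxy-7-methyl-3-oxooctanoate
Conditions: Li2NiBr4, THF, 0 °C → rt; pH 7 buffer
Reagents that add atoms: dilithium tetrabromonickelate [Li+].[Li+].[Ni+2].[Br-].[Br-].[Br-].[Br-]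
Why: SN2 opening of the epoxide by bromide from Li2NiBr4 at the secondary carbon with inversion, as in step 5, sets the (6S) bromide.

Step 13
Reactants: 19 tert-butyl (6S)-6-bromo-7-hydroxy-7-methyl-3-oxooctanoate
Product: 21 tert-butyl (1S,5S)-5-bromo-6,6-dimethyl-2-oxocyclohexane-1-carboxylate, via bromonium ion 20 (not isolated)
Conditions: SnCl4 (2.2 equiv), CH2Cl2, −78 → −30 °C; aq. NaHCO3
Reagents that add atoms: none
Why: Same bromonium-initiated cation–olefin closure as step 6 (ionisation of the tertiary alcohol with bromine participation, then 6-(enolendo)-exo-tet C-alkylation of the tin enolate): the bromide centre is untouched and the ester should settle equatorial, cis to bromine.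

Step 14
Reactants: 21 tert-butyl (1S,5S)-5-bromo-6,6-dimethyl-2-oxocyclohexane-1-carboxylate
Product: 22 (4S)-4-bromo-3,3-dimethylcyclohexan-1-one
Conditions: CF3CO2H, CH2Cl2, rt; then toluene, 80 °C
Reagents that add atoms: none
Why: Acidolysis of the tert-butyl ester and thermal decarboxylation of the β-keto acid; the equatorial bromide next to the quaternary carbon has no anti-periplanar hydrogen and should survive.

**Coupling and completion**

Step 15
Reactants: 13 (1S,2R,5S,6S)-5-bromo-6-{2-[(tert-butyldiphenylsilyl)oxy]ethyl}-1-ethynyl-2,6-dimethyl-2-[(triethylsilyl)oxy]cyclohexane; 22 (4S)-4-bromo-3,3-dimethylcyclohexan-1-one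
Product: 24 (1R,4S)-4-bromo-1-{[(1S,2R,5S,6S)-5-bromo-6-{2-[(tert-butyldiphenylsilyl)oxy]ethyl}-2,6-dimethyl-2-[(triethylsilyl)oxy]cyclohexyl]ethynyl}-3,3-dimethylcyclohexyl acetate, via lithium alkoxide 23 (not isolated)
Conditions: 13, n-BuLi, THF, −78 °C; then 22, −78 → −20 °C; then Ac2O, −20 °C → rt
Reagents that add atoms: acetic anhydride CC(=O)OC(C)=O
Why: 1,2-Addition of the lithium acetylide to the ketone: the axial C3 methyl blocks axial attack, so the alkyne should enter equatorially on the chair with equatorial bromine, leaving oxygen axial and cis to bromine (1R), and the alkoxide is trapped as the acetate (a minor C1 epimer arising from the other chair would be removed by chromatography).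

Step 16
Reactants: 24 (1R,4S)-4-bromo-1-{[(1S,2R,5S,6S)-5-bromo-6-{2-[(tert-butyldiphenylsilyl)oxy]ethyl}-2,6-dimethyl-2-[(triethylsilyl)oxy]cyclohexyl]ethynyl}-3,3-dimethylcyclohexyl acetate
Product: 25 (1R,4S)-4-bromo-1-{(Z)-2-[(1S,2R,5S,6S)-5-bromo-6-{2-[(tert-butyldiphenylsilyl)oxy]ethyl}-2,6-dimethyl-2-[(triethylsilyl)oxy]cyclohexyl]ethenyl}-3,3-dimethylcyclohexyl acetate
Conditions: H2 (1 atm), Pd/CaCO3 poisoned with Pb(OAc)2 (Lindlar catalyst), quinoline, EtOAc, rt
Reagents that add atoms: none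
Why: Lindlar semihydrogenation adds H2 syn and should stop at the Z-alkene; alkyl bromides, the acetate and the silyl ethers are inert.

Step 17
Reactants: 25 (1R,4S)-4-bromo-1-{(Z)-2-[(1S,2R,5S,6S)-5-bromo-6-{2-[(tert-butyldiphenylsilyl)oxy]ethyl}-2,6-dimethyl-2-[(triethylsilyl)oxy]cyclohexyl]ethenyl}-3,3-dimethylcyclohexyl acetate
Product: 26 (1R,4S)-4-bromo-1-{(Z)-2-[(1S,2R,5S,6S)-5-bromo-2-hydroxy-6-(2-hydroxyethyl)-2,6-dimethylcyclohexyl]ethenyl}-3,3-dimethylcyclohexyl acetate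
Conditions: Bu4NF, AcOH, THF, rt
Reagents that add atoms: none
Why: Fluoride-mediated desilylation removes both silyl ethers; buffering with acetic acid should keep the tertiary acetate in place.

Step 18
Reactants: 26 (1R,4S)-4-bromo-1-{(Z)-2-[(1S,2R,5S,6S)-5-bromo-2-hydroxy-6-(2-hydroxyethyl)-2,6-dimethylcyclohexyl]ethenyl}-3,3-dimethylcyclohexyl acetate
Product: 27 (1R,4S)-4-bromo-1-{(Z)-2-[(1S,2R,5S,6S)-5-bromo-2-hydroxy-2,6-dimethyl-6-(2-oxoethyl)cyclohexyl]ethenyl}-3,3-dimethylcyclohexyl acetate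
Conditions: Dess–Martin periodinane, NaHCO3, CH2Cl2, 0 °C → rt
Reagents that add atoms: none
Why: Dess–Martin oxidation of the only primary alcohol to the aldehyde; the tertiary alcohol cannot be oxidised.

Step 19
Reactants: 27 (1R,4S)-4-bromo-1-{(Z)-2-[(1S,2R,5S,6S)-5-bromo-2-hydroxy-2,6-dimethyl-6-(2-oxoethyl)cyclohexyl]ethenyl}-3,3-dimethylcyclohexyl acetate
Product: 28 (1R,4S)-4-bromo-1-{(Z)-2-[(1S,2R,5S,6S)-5-bromo-2-hydroxy-6-[(2E)-2-(hydroxyimino)ethyl]-2,6-dimethylcyclohexyl]ethenyl}-3,3-dimethylcyclohexyl acetate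
Conditions: NH2OH·HCl, pyridine, EtOH, rt
Reagents that add atoms: hydroxylamine hydrochloride NO.Cl
Why: Condensation of the aldehyde with hydroxylamine gives the aldoxime (oxime formation); no stereocentre is touched.

Step 20
Reactants: 28 (1R,4S)-4-bromo-1-{(Z)-2-[(1S,2R,5S,6S)-5-bromo-2-hydroxy-6-[(2E)-2-(hydroxyimino)ethyl]-2,6-dimethylcyclohexyl]ethenyl}-3,3-dimethylcyclohexyl acetate
Product: 30 ring A-closed isoxazoline (4,5-dihydroisoxazole fused across C1–C2 of the hydrindane; see compound list), via nitrile oxide 29 (not isolated)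
Conditions: NaOCl (aq.), CH2Cl2, 0 °C → rt
Reagents that add atoms: none
Why: Hypochlorite oxidation gives nitrile oxide 29, whose intramolecular nitrile oxide–alkene cycloaddition (INOC) closes ring A: the syn addition across the Z-alkene joins C2–C1 and O–C1' on one face, and allylic 1,3-strain (C7a–H eclipsing the alkene) should steer the dipole to the face that places the side chain trans to C7, setting C1 (S) and C1' (R).

Step 21
Reactants: 30 ring A-closed isoxazoline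
Product: 31 (1R,4S)-4-bromo-1-{(R)-[(1R,3aS,4S,7R,7aS)-4-bromo-7-hydroxy-3a,7-dimethyl-2-oxooctahydro-1H-inden-1-yl](hydroxy)methyl}-3,3-dimethylcyclohexyl acetate
Conditions: Mo(CO)6, MeCN/H2O, 80 °C
Reagents that add atoms: water O
Why: Mo(CO)6-mediated reductive N–O cleavage followed by hydrolysis of the β-hydroxy imine should give the β-hydroxy ketone without touching the C–Br bonds; C1 keeps its more stable configuration (side chain trans to C7).

Step 22
Reactants: 31 (1R,4S)-4-bromo-1-{(R)-[(1R,3aS,4S,7R,7aS)-4-bromo-7-hydroxy-3a,7-dimethyl-2-oxooctahydro-1H-inden-1-yl](hydroxy)methyl}-3,3-dimethylcyclohexyl acetate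
Product: 32 (1R,4S)-4-bromo-1-{(R)-[(1S,2R,3aS,4S,7R,7aS)-4-bromo-2,7-dihydroxy-3a,7-dimethyloctahydro-1H-inden-1-yl](hydroxy)methyl}-3,3-dimethylcyclohexyl acetate
Conditions: Et2BOMe, THF/MeOH, −78 °C; NaBH4; then AcOH; MeOH (evaporation)
Reagents that add atoms: none
Why: Narasaka–Prasad reduction: the diethylboron chelate of the β-hydroxy ketone holds the side chain over the α face, so external hydride should add to C2 from the β face and give the 1,3-syn diol (2R).

Step 23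
Reactants: 32 (1R,4S)-4-bromo-1-{(R)-[(1S,2R,3aS,4S,7R,7aS)-4-bromo-2,7-dihydroxy-3a,7-dimethyloctahydro-1H-inden-1-yl](hydroxy)methyl}-3,3-dimethylcyclohexyl acetate
Product: 33 (R)-[(1R,4S)-4-bromo-1-hydroxy-3,3-dimethylcyclohexyl][(1S,2R,3aS,4S,7R,7aS)-4-bromo-2,7-dihydroxy-3a,7-dimethyloctahydro-1H-inden-1-yl]methyl acetate
Conditions: DBU (0.2 equiv), CH2Cl2, 0 °C → rt
Reagents that add atoms: none
Why: Base-catalysed 1,2-acyl migration through a five-membered orthoester alkoxide should move the acetyl group from the congested tertiary oxygen to the neighbouring secondary C1' oxygen, the thermodynamically preferred ester, which gives the target.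

**Compound list**

1 | tert-butyl(but-3-yn-1-yloxy)diphenylsilane | C#CCCO[Si](c1ccccc1)(c1ccccc1)C(C)(C)C | starting material
2 | (2E)-5-[(tert-butyldiphenylsilyl)oxy]-3-methylpent-2-en-1-ol | CC(C)(C)[Si](c1ccccc1)(c1ccccc1)OCC/C(C)=C/CO | intermediate
3 | [(2R,3R)-3-{2-[(tert-butyldiphenylsilyl)oxy]ethyl}-3-methyloxiran-2-yl]methanol | CC(C)(C)[Si](c1ccccc1)(c1ccccc1)OCC[C@@]1(C)O[C@@H]1CO | intermediate
4 | [(2R,3R)-3-{2-[(tert-butyldiphenylsilyl)oxy]ethyl}-3-methyloxiran-2-yl]methyl 4-methylbenzenesulfonate | CC(C)(C)[Si](c1ccccc1)(c1ccccc1)OCC[C@@]1(C)O[C@@H]1COS(=O)(=O)c1ccc(C)cc1 | intermediate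
5 | methyl 3-oxobutanoate (methyl acetoacetate) | CC(=O)CC(=O)OC | starting material
6 | methyl 5-[(2R,3R)-3-{2-[(tert-butyldiphenylsilyl)oxy]ethyl}-3-methyloxiran-2-yl]-3-oxopentanoate | CC(C)(C)[Si](c1ccccc1)(c1ccccc1)OCC[C@@]1(C)O[C@@H]1CCC(=O)CC(=O)OC | intermediate
7 | methyl (6S,7R)-6-bromo-9-[(tert-butyldiphenylsilyl)oxy]-7-hydroxy-7-methyl-3-oxononanoate | CC(C)(C)[Si](c1ccccc1)(c1ccccc1)OCC[C@@](C)(O)[C@@H](Br)CCC(=O)CC(=O)OC | intermediate
8 | methyl 5-[(2S,3S)-3-{2-[(tert-butyldiphenylsilyl)oxy]ethyl}-3-methylbromiran-1-ium-2-yl]-3-oxopentanoate (bromonium ion) | CC(C)(C)[Si](c1ccccc1)(c1ccccc1)OCC[C@]1(C)[Br+][C@H]1CCC(=O)CC(=O)OC | intermediate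
9 | methyl (1S,5S,6S)-5-bromo-6-{2-[(tert-butyldiphenylsilyl)oxy]ethyl}-6-methyl-2-oxocyclohexane-1-carboxylate | CC(C)(C)[Si](c1ccccc1)(c1ccccc1)OCC[C@]1(C)[C@@H](Br)CCC(=O)[C@H]1C(=O)OC | intermediate
10 | methyl (1S,2R,5S,6S)-5-bromo-6-{2-[(tert-butyldiphenylsilyl)oxy]ethyl}-2-hydroxy-2,6-dimethylcyclohexane-1-carboxylate | CC(C)(C)[Si](c1ccccc1)(c1ccccc1)OCC[C@]1(C)[C@@H](Br)CC[C@@](C)(O)[C@H]1C(=O)OC | intermediate
11 | methyl (1S,2R,5S,6S)-5-bromo-6-{2-[(tert-butyldiphenylsilyl)oxy]ethyl}-2,6-dimethyl-2-[(triethylsilyl)oxy]cyclohexane-1-carboxylate | CC(C)(C)[Si](c1ccccc1)(c1ccccc1)OCC[C@]1(C)[C@@H](Br)CC[C@@](C)(O[Si](CC)(CC)CC)[C@H]1C(=O)OC | intermediate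
12 | (1S,2R,5S,6S)-5-bromo-6-{2-[(tert-butyldiphenylsilyl)oxy]ethyl}-2,6-dimethyl-2-[(triethylsilyl)oxy]cyclohexane-1-carbaldehyde | CC(C)(C)[Si](c1ccccc1)(c1ccccc1)OCC[C@]1(C)[C@@H](Br)CC[C@@](C)(O[Si](CC)(CC)CC)[C@H]1C=O | intermediate
13 | (1S,2R,5S,6S)-5-bromo-6-{2-[(tert-butyldiphenylsilyl)oxy]ethyl}-1-ethynyl-2,6-dimethyl-2-[(triethylsilyl)oxy]cyclohexane | CC(C)(C)[Si](c1ccccc1)(c1ccccc1)OCC[C@]1(C)[C@@H](Br)CC[C@@](C)(O[Si](CC)(CC)CC)[C@H]1C#C | intermediate
14 | 3-methylbut-2-en-1-ol | CC(C)=CCO | starting material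
15 | [(2R)-3,3-dimethyloxiran-2-yl]methanol | CC1(C)O[C@@H]1CO | intermediate
16 | [(2R)-3,3-dimethyloxiran-2-yl]methyl 4-methylbenzenesulfonate | CC1(C)O[C@@H]1COS(=O)(=O)c1ccc(C)cc1 | intermediate
17 | tert-butyl 3-oxobutanoate | CC(=O)CC(=O)OC(C)(C)C | starting material
18 | tert-butyl 5-[(2R)-3,3-dimethyloxiran-2-yl]-3-oxopentanoate | CC1(C)O[C@@H]1CCC(=O)CC(=O)OC(C)(C)C | intermediate
19 | tert-butyl (6S)-6-bromo-7-hydroxy-7-methyl-3-oxooctanoate | CC(C)(O)[C@@H](Br)CCC(=O)CC(=O)OC(C)(C)C | intermediate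
20 | tert-butyl 5-[(2S)-3,3-dimethylbromiran-1-ium-2-yl]-3-oxopentanoate (bromonium ion) | CC1(C)[Br+][C@H]1CCC(=O)CC(=O)OC(C)(C)C | intermediate
21 | tert-butyl (1S,5S)-5-bromo-6,6-dimethyl-2-oxocyclohexane-1-carboxylate | CC(C)(C)OC(=O)[C@@H]1C(=O)CC[C@H](Br)C1(C)C | intermediate
22 | (4S)-4-bromo-3,3-dimethylcyclohexan-1-one | O=C1CC[C@H](Br)C(C)(C)C1 | intermediate
23 | lithium (1R,4S)-4-bromo-1-{[(1S,2R,5S,6S)-5-bromo-6-{2-[(tert-butyldiphenylsilyl)oxy]ethyl}-2,6-dimethyl-2-[(triethylsilyl)oxy]cyclohexyl]ethynyl}-3,3-dimethylcyclohexan-1-olate | [Li+].CC(C)(C)[Si](c1ccccc1)(c1ccccc1)OCC[C@]1(C)[C@@H](Br)CC[C@@](C)(O[Si](CC)(CC)CC)[C@H]1C#C[C@@]1([O-])CC[C@H](Br)C(C)(C)C1 | intermediate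
24 | (1R,4S)-4-bromo-1-{[(1S,2R,5S,6S)-5-bromo-6-{2-[(tert-butyldiphenylsilyl)oxy]ethyl}-2,6-dimethyl-2-[(triethylsilyl)oxy]cyclohexyl]ethynyl}-3,3-dimethylcyclohexyl acetate | CC(C)(C)[Si](c1ccccc1)(c1ccccc1)OCC[C@]1(C)[C@@H](Br)CC[C@@](C)(O[Si](CC)(CC)CC)[C@H]1C#C[C@@]1(OC(C)=O)CC[C@H](Br)C(C)(C)C1 | intermediate
25 | (1R,4S)-4-bromo-1-{(Z)-2-[(1S,2R,5S,6S)-5-bromo-6-{2-[(tert-butyldiphenylsilyl)oxy]ethyl}-2,6-dimethyl-2-[(triethylsilyl)oxy]cyclohexyl]ethenyl}-3,3-dimethylcyclohexyl acetate | CC(C)(C)[Si](c1ccccc1)(c1ccccc1)OCC[C@]1(C)[C@@H](Br)CC[C@@](C)(O[Si](CC)(CC)CC)[C@H]1/C=C\[C@@]1(OC(C)=O)CC[C@H](Br)C(C)(C)C1 | intermediate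
26 | (1R,4S)-4-bromo-1-{(Z)-2-[(1S,2R,5S,6S)-5-bromo-2-hydroxy-6-(2-hydroxyethyl)-2,6-dimethylcyclohexyl]ethenyl}-3,3-dimethylcyclohexyl acetate | OCC[C@]1(C)[C@@H](Br)CC[C@@](C)(O)[C@H]1/C=C\[C@@]1(OC(C)=O)CC[C@H](Br)C(C)(C)C1 | intermediate
27 | (1R,4S)-4-bromo-1-{(Z)-2-[(1S,2R,5S,6S)-5-bromo-2-hydroxy-2,6-dimethyl-6-(2-oxoethyl)cyclohexyl]ethenyl}-3,3-dimethylcyclohexyl acetate | O=CC[C@]1(C)[C@@H](Br)CC[C@@](C)(O)[C@H]1/C=C\[C@@]1(OC(C)=O)CC[C@H](Br)C(C)(C)C1 | intermediate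
28 | (1R,4S)-4-bromo-1-{(Z)-2-[(1S,2R,5S,6S)-5-bromo-2-hydroxy-6-[(2E)-2-(hydroxyimino)ethyl]-2,6-dimethylcyclohexyl]ethenyl}-3,3-dimethylcyclohexyl acetate | O/N=C/C[C@]1(C)[C@@H](Br)CC[C@@](C)(O)[C@H]1/C=C\[C@@]1(OC(C)=O)CC[C@H](Br)C(C)(C)C1 | intermediate
29 | nitrile oxide of 28 (C≡N+–O− in place of CH=N–OH; all other centres as in 28) | [O-][N+]#CC[C@]1(C)[C@@H](Br)CC[C@@](C)(O)[C@H]1/C=C\[C@@]1(OC(C)=O)CC[C@H](Br)C(C)(C)C1 | intermediate
30 | isoxazoline: 4,5-dihydroisoxazole fused across C1–C2 of the (3aS,4S,7R,7aS)-4-bromo-7-hydroxy-3a,7-dimethylhydrindane (isoxazoline C3 = hydrindane C2; C4 = hydrindane C1, S; C5 = C1', R, bearing the (1R,4S)-1-acetoxy-4-bromo-3,3-dimethylcyclohexyl group) | O1N=C2C[C@]3(C)[C@@H](Br)CC[C@@](C)(O)[C@H]3[C@@H]2[C@@H]1[C@@]1(OC(C)=O)CC[C@H](Br)C(C)(C)C1 | intermediate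
31 | (1R,4S)-4-bromo-1-{(R)-[(1R,3aS,4S,7R,7aS)-4-bromo-7-hydroxy-3a,7-dimethyl-2-oxooctahydro-1H-inden-1-yl](hydroxy)methyl}-3,3-dimethylcyclohexyl acetate | O=C1C[C@]2(C)[C@@H](Br)CC[C@@](C)(O)[C@H]2[C@@H]1[C@@H](O)[C@@]1(OC(C)=O)CC[C@H](Br)C(C)(C)C1 | intermediate
32 | (1R,4S)-4-bromo-1-{(R)-[(1S,2R,3aS,4S,7R,7aS)-4-bromo-2,7-dihydroxy-3a,7-dimethyloctahydro-1H-inden-1-yl](hydroxy)methyl}-3,3-dimethylcyclohexyl acetate | O[C@@H]1C[C@]2(C)[C@@H](Br)CC[C@@](C)(O)[C@H]2[C@@H]1[C@@H](O)[C@@]1(OC(C)=O)CC[C@H](Br)C(C)(C)C1 | intermediate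
33 | (R)-[(1R,4S)-4-bromo-1-hydroxy-3,3-dimethylcyclohexyl][(1S,2R,3aS,4S,7R,7aS)-4-bromo-2,7-dihydroxy-3a,7-dimethyloctahydro-1H-inden-1-yl]methyl acetate | CC(=O)O[C@H]([C@@H]1[C@H](O)C[C@]2(C)[C@@H](Br)CC[C@@](C)(O)[C@@H]12)[C@@]1(O)CC[C@H](Br)C(C)(C)C1 | target

**Count.** Total step count: 23. Longest linear sequence: 18 steps (steps 1–9 and 15–23).

**Steps most likely to fail**

Step 6. The ketone oxygen may alkylate instead of carbon (cyclic enol ether), the bromonium ion may be lost by proton loss or a 1,2-shift, or bromonium transfer may erode enantiopurity. The fallback sets out from 2 and comes back at 9. Alcohol 2 is converted with PBr3 (Et2O, 0 °C) into tert-butyl{[(3E)-5-bromo-3-methylpent-3-en-1-yl]oxy}diphenylsilane F1, which alkylates the dianion of 5 to methyl (6E)-9-[(tert-butyldiphenylsilyl)oxy]-7-methyl-3-oxonon-6-enoate F2. Direct halonium-induced cyclisation of F2 with Et2SBr·SbCl5Br in MeNO2 at −25 °C should give 9 as the racemate, that is together with methyl (1R,5R,6R)-5-bromo-6-{2-[(tert-butyldiphenylsilyl)oxy]ethyl}-6-methyl-2-oxocyclohexane-1-carboxylate F3. Chromatography on a chiral stationary phase then returns enantiopure 9.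

Step 5. Bromide may attack the tertiary oxirane carbon, or the enol oxygen may open the activated epoxide to a tetrahydrofuran. The fallback sets out from 6 and comes back at 9, using the opposite regiochemistry on purpose. Anhydrous HBr (Et2O, −20 °C) opens 6 at the tertiary carbon with inversion to methyl (6R,7S)-7-bromo-9-[(tert-butyldiphenylsilyl)oxy]-6-hydroxy-7-methyl-3-oxononanoate F4. MsCl/Et3N gives methyl (6R,7S)-7-bromo-9-[(tert-butyldiphenylsilyl)oxy]-6-[(methanesulfonyl)oxy]-7-methyl-3-oxononanoate F5. On solvolysis in (CF3)2CHOH with 2,6-lutidine the neighbouring tertiary bromide should displace the mesylate with inversion, giving the same bromonium ion 8, which closes to 9.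

Step 7. The organometallic may enolise the β-keto ester instead of adding, returning 9. The fallback sets out from 9 and comes back at 13, with the methyl group added only after the ester has been homologated:
- NaBH4 (MeOH, −40 °C) gives methyl (1S,2R,5S,6S)-5-bromo-6-{2-[(tert-butyldiphenylsilyl)oxy]ethyl}-2-hydroxy-6-methylcyclohexane-1-carboxylate F6.
- Et3SiOTf/2,6-lutidine gives methyl (1S,2R,5S,6S)-5-bromo-6-{2-[(tert-butyldiphenylsilyl)oxy]ethyl}-6-methyl-2-[(triethylsilyl)oxy]cyclohexane-1-carboxylate F7.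
- iBu2AlH followed by the Ohira–Bestmann reagent gives (1S,2R,5S,6S)-5-bromo-6-{2-[(tert-butyldiphenylsilyl)oxy]ethyl}-1-ethynyl-6-methyl-2-[(triethylsilyl)oxy]cyclohexane F8.
- Pyridinium p-toluenesulfonate in MeOH removes only the secondary silyl ether, giving (1R,2S,3S,4S)-4-bromo-3-{2-[(tert-butyldiphenylsilyl)oxy]ethyl}-2-ethynyl-3-methylcyclohexan-1-ol F9.
- Dess–Martin oxidation gives (2S,3S,4S)-4-bromo-3-{2-[(tert-butyldiphenylsilyl)oxy]ethyl}-2-ethynyl-3-methylcyclohexan-1-one F10.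
- MeMgBr/CeCl3 should add equatorially to this ordinary ketone, giving (1R,2S,3S,4S)-4-bromo-3-{2-[(tert-butyldiphenylsilyl)oxy]ethyl}-2-ethynyl-1,3-dimethylcyclohexan-1-ol F11.
- Et3SiOTf/2,6-lutidine then gives 13.

Further compounds
F1 | step 6 | tert-butyl{[(3E)-5-bromo-3-methylpent-3-en-1-yl]oxy}diphenylsilane | CC(C)(C)[Si](c1ccccc1)(c1ccccc1)OCC/C(C)=C/CBr
F2 | step 6 | methyl (6E)-9-[(tert-butyldiphenylsilyl)oxy]-7-methyl-3-oxonon-6-enoate | CC(C)(C)[Si](c1ccccc1)(c1ccccc1)OCC/C(C)=C/CCC(=O)CC(=O)OC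
F3 | step 6 | methyl (1R,5R,6R)-5-bromo-6-{2-[(tert-butyldiphenylsilyl)oxy]ethyl}-6-methyl-2-oxocyclohexane-1-carboxylate (enantiomer of 9) | CC(C)(C)[Si](c1ccccc1)(c1ccccc1)OCC[C@@]1(C)[C@H](Br)CCC(=O)[C@@H]1C(=O)OC
F4 | step 5 | methyl (6R,7S)-7-bromo-9-[(tert-butyldiphenylsilyl)oxy]-6-hydroxy-7-methyl-3-oxononanoate | CC(C)(C)[Si](c1ccccc1)(c1ccccc1)OCC[C@](C)(Br)[C@H](O)CCC(=O)CC(=O)OC
F5 | step 5 | methyl (6R,7S)-7-bromo-9-[(tert-butyldiphenylsilyl)oxy]-6-[(methanesulfonyl)oxy]-7-methyl-3-oxononanoate | CC(C)(C)[Si](c1ccccc1)(c1ccccc1)OCC[C@](C)(Br)[C@H](OS(C)(=O)=O)CCC(=O)CC(=O)OC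
F6 | step 7 | methyl (1S,2R,5S,6S)-5-bromo-6-{2-[(tert-butyldiphenylsilyl)oxy]ethyl}-2-hydroxy-6-methylcyclohexane-1-carboxylate | CC(C)(C)[Si](c1ccccc1)(c1ccccc1)OCC[C@]1(C)[C@@H](Br)CC[C@@H](O)[C@H]1C(=O)OC
F7 | step 7 | methyl (1S,2R,5S,6S)-5-bromo-6-{2-[(tert-butyldiphenylsilyl)oxy]ethyl}-6-methyl-2-[(triethylsilyl)oxy]cyclohexane-1-carboxylate | CC(C)(C)[Si](c1ccccc1)(c1ccccc1)OCC[C@]1(C)[C@@H](Br)CC[C@@H](O[Si](CC)(CC)CC)[C@H]1C(=O)OC
F8 | step 7 | (1S,2R,5S,6S)-5-bromo-6-{2-[(tert-butyldiphenylsilyl)oxy]ethyl}-1-ethynyl-6-methyl-2-[(triethylsilyl)oxy]cyclohexane | CC(C)(C)[Si](c1ccccc1)(c1ccccc1)OCC[C@]1(C)[C@@H](Br)CC[C@@H](O[Si](CC)(CC)CC)[C@H]1C#C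
F9 | step 7 | (1R,2S,3S,4S)-4-bromo-3-{2-[(tert-butyldiphenylsilyl)oxy]ethyl}-2-ethynyl-3-methylcyclohexan-1-ol | CC(C)(C)[Si](c1ccccc1)(c1ccccc1)OCC[C@]1(C)[C@@H](Br)CC[C@@H](O)[C@H]1C#C
F10 | step 7 | (2S,3S,4S)-4-bromo-3-{2-[(tert-butyldiphenylsilyl)oxy]ethyl}-2-ethynyl-3-methylcyclohexan-1-one | CC(C)(C)[Si](c1ccccc1)(c1ccccc1)OCC[C@]1(C)[C@@H](Br)CCC(=O)[C@H]1C#C
F11 | step 7 | (1R,2S,3S,4S)-4-bromo-3-{2-[(tert-butyldiphenylsilyl)oxy]ethyl}-2-ethynyl-1,3-dimethylcyclohexan-1-ol | CC(C)(C)[Si](c1ccccc1)(c1ccccc1)OCC[C@]1(C)[C@@H](Br)CC[C@@](C)(O)[C@H]1C#C
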